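## Retrosynthetic overview

1. The bond made in the key step is the CH2–CH2 link between the methylene on C1 of the 2,6,6-trimethylcyclohexene ring and the methylene on the chain C(CH3)=CH alkene. Both carbons are allylic (ring C1=C2 alkene, CH2–CH2, chain alkene form a 1,5-diene). The ring-side carbon can therefore be a sulfonyl-stabilised allyl anion whose other terminus (ring C2, bearing CH3) is blocked, and the chain-side carbon the primary terminus of an (E)-2-methyl-π-allyl-palladium. They are joined by a Pd-catalysed decarboxylative allylation of an α-sulfonyl acid with an allylic carbonate; CO2H and SO2Ph are temporary activators (CO2 leaves in the key step, PhSO2 in step 15).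
2. Chain half: the 1,5-diol is carried as a temporary 5,6-dihydro-2H-pyran-2-one ring (RCM), which fixes the C(CH2OH)=CH geometry and masks both hydroxyls until reductive opening. The (R)-carbinol comes from Keck allylation of furan-3-carbaldehyde, the (E)-allylic terminus from SeO2 oxidation.
3. The butenolide is carried as the 3-substituted furan ring and unveiled last (singlet oxygen, then NaBH4).
4. Ring order: cyclohexene (bought) → dihydropyranone by RCM (temporary, opened in step 14) → furan (bought) → butenolide (steps 16–17).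

Key step: step 13

Remark: the carbon bearing PhSO2 in 5, 17, 18 and 19 is a stereocentre of no consequence (epimer mixtures, erased in step 15); 21–22 are mixtures at the peroxide/hemiacetal carbons and converge in step 17.

## Route

Step 1
Reactants: 1 β-cyclocitral
Product: 2 β-cyclogeraniol
Conditions: NaBH4, MeOH, 0 °C
Reagents that add atoms: none
Why: Borohydride 1,2-reduction of the hindered enal carbonyl gives the primary allylic alcohol without touching the tetrasubstituted alkene; no stereocentre is formed.

Step 2
Reactants: 2 β-cyclogeraniol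
Product: 3 β-cyclogeranyl bromide
Conditions: PBr3 (0.4 equiv), pyridine (cat.), Et2O, 0 °C
Reagents that add atoms: phosphorus tribromide, BrP(Br)Br
Why: Bromination of a primary allylic alcohol with PBr3 (SN2 at the primary carbon), the transposed product being a tertiary bromide at a fully substituted ring carbon and therefore disfavoured.

Step 3
Reactants: 3 β-cyclogeranyl bromide
Product: 4 β-cyclogeranyl phenyl sulfone
Conditions: PhSO2Na, DMF, 23 °C
Reagents that add atoms: sodium benzenesulfinate, [Na+].[O-]S(=O)c1ccccc1
Why: S-alkylation of the sulfinate by the allylic bromide (sulfone synthesis by SN2), the soft sulfur end reacting at the unhindered primary carbon.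

Step 4
Reactants: 4 β-cyclogeranyl phenyl sulfone
Product: 5 α-sulfonyl acid
Conditions: n-BuLi, THF, −78 °C; transfer onto excess CO2 in THF, −78 °C; cold aq. HCl
Reagents that add atoms: carbon dioxide, O=C=O
Why: Carboxylation of the α-sulfonyl allyl carbanion at its α-carbon (the γ-carbon is the fully substituted ring C2); inverse addition to excess CO2 limits proton transfer from the product.

Step 5
Reactants: 6 tert-butyl diethylphosphonoacetate; 7 5-bromo-2-methylpent-2-ene
Product: 8 alkylated phosphonoacetate
Conditions: NaH, DMF, 0 → 60 °C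
Reagents that add atoms: none
Why: C-alkylation of the phosphonoacetate anion by the primary homoallylic bromide (SN2).

Step 6
Reactants: 8 alkylated phosphonoacetate
Product: 9 tert-butyl 2-(homoprenyl)acrylate
Conditions: HCHO (37% aq.), K2CO3, THF/H2O, 70 °C
Reagents that add atoms: formaldehyde, C=O
Why: Horner–Wadsworth–Emmons methylenation with formaldehyde (Villiéras conditions) turns the α-alkyl phosphonoacetate into the 2-substituted acrylate; the tert-butyl ester survives aqueous carbonate.

Step 7
Reactants: 9 tert-butyl 2-(homoprenyl)acrylate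
Product: 10 (E)-allylic alcohol
Conditions: SeO2 (0.3 equiv), t-BuOOH (70% aq.), salicylic acid (cat.), CH2Cl2, 23 °C
Reagents that add atoms: tert-butyl hydroperoxide, CC(C)(C)OO
Why: SeO2 allylic oxidation (ene reaction then [2,3]-shift) attacks the (E)-methyl of the electron-rich trisubstituted alkene and so sets the E-allylic alcohol; the electron-poor acrylate is not an ene partner.

Step 8
Reactants: 10 (E)-allylic alcohol
Product: 11 allylic methyl carbonate
Conditions: ClCO2Me, pyridine, CH2Cl2, 0 °C
Reagents that add atoms: methyl chloroformate, COC(=O)Cl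
Why: O-acylation of the primary alcohol with a chloroformate; the carbonate serves as protecting group now and as the Pd leaving group in step 13.

Step 9
Reactants: 11 allylic methyl carbonate
Product: 12 acrylic acid
Conditions: TFA/CH2Cl2 (1:4), 0 → 23 °C
Reagents that add atoms: none
Why: Acidolysis of the tert-butyl ester (loss of isobutene) leaves the allylic carbonate and both alkenes intact, as in the TFA stability of allyl carbonates.

Step 10
Reactants: 13 furan-3-carbaldehyde
Product: 14 (R)-homoallylic alcohol
Conditions: allyl-SnBu3, (R)-BINOL (20 mol%), Ti(OiPr)4 (10 mol%), 4 Å MS, CH2Cl2, −20 °C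
Reagents that add atoms: allyltributylstannane, C=CC[Sn](CCCC)(CCCC)CCCC
Why: Keck asymmetric allylation; the (R)-BINOL–Ti Lewis acid directs the allyl group to the Re face of the aryl-type aldehyde and so sets the (R)-carbinol.

Step 11
Reactants: 12 acrylic acid; 14 (R)-homoallylic alcohol
Product: 15 diene ester
Conditions: DCC, DMAP (cat.), CH2Cl2, 0 → 23 °C
Reagents that add atoms: none
Why: Steglich esterification acylates the O–H bond without breaking the C–O bond, so the (R)-centre is retained.

Step 12
Reactants: 15 diene ester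
Product: 16 lactone allylic carbonate
Conditions: Grubbs II (5 mol%), CH2Cl2 (5 mM), 40 °C
Reagents that add atoms: none
Why: Ring-closing metathesis between the terminal alkene and the 1,1-disubstituted acrylate closes the six-membered α,β-unsaturated lactone, whose endocyclic alkene necessarily holds the carbonyl carbon and the ring CH2 cis; the trisubstituted chain alkene would give only a nine-membered ring and stays out.

Step 13
Reactants: 5 α-sulfonyl acid; 16 lactone allylic carbonate
Product: 18 sulfone lactone, via allyl ester 17 (not isolated)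
Conditions: Pd(PPh3)4 (5 mol%), degassed toluene, 23 °C then 80 °C
Reagents that add atoms: none
Why: Pd(0) ionises the allylic carbonate of 16 (CO2 and methoxide leave, the methoxide being protonated by acid 5) to an (E)-configured 2-methyl-π-allyl-Pd carboxylate ion pair that first collapses reversibly to allyl ester 17; on warming, re-ionisation and decarboxylation give a sulfonyl-stabilised allyl anion at the ring-bound carbon, which attacks the π-allyl to form the CH–CH2 bond. The closest known reaction type is the Pd-catalysed decarboxylative allylation of allyl α-sulfonylacetates (Tsuji–Trost manifold), preceded by Pd-catalysed O-allylation of a carboxylic acid with an allylic carbonate. No ring is closed. The only new stereocentre is the sulfonyl-bearing carbon, which is uncontrolled and erased in step 15. Three selectivities are needed: attack at the primary π-allyl terminus (secured by the bulk of the secondary carbanion next to the trimethylcyclohexenyl group), α- and not γ-attack of the allyl anion (the γ-carbon is the fully substituted ring C2), and retention of the (E)-alkene (the syn π-allyl can isomerise only through σ-Pd at the hindered secondary terminus). The neutral conditions leave the enoate lactone and the furan untouched, which a preformed lithio sulfone would not.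

Step 14
Reactants: 18 sulfone lactone
Product: 19 sulfone diol
Conditions: DIBAL-H (5 equiv), CH2Cl2, −78 → 0 °C; Rochelle salt work-up
Reagents that add atoms: none
Why: DIBAL-H 1,2-reduction of the unsaturated δ-lactone through the lactol to the ene-1,5-diol transfers the ring-locked alkene geometry into the CH2OH/CH2CH(OH) cis relationship; the C6–O bond is not broken, so the (R)-centre is kept, and sulfone and furan are inert.

Step 15
Reactants: 19 sulfone diol
Product: 20 furan diol
Conditions: Li (excess), EtNH2/THF, −78 °C; solid NH4Cl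
Reagents that add atoms: none
Why: Dissolving-metal reductive desulfonylation: electron transfer cleaves the allylic C–S bond and the allyl anion is protonated at its less substituted terminus (the former sulfonyl carbon), which keeps the tetrasubstituted ring alkene in place; isolated alkenes, alkoxides and the furan are not reduced at −78 °C.

Step 16
Reactants: 20 furan diol
Product: 22 hydroxybutenolide, via furan endoperoxide 21 (not isolated)
Conditions: O2, hν (visible), rose bengal (cat.), i-Pr2NEt, CH2Cl2, −78 °C
Reagents that add atoms: dioxygen, O=O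
Why: [4+2] cycloaddition of singlet oxygen to the furan and base-induced (Kornblum–DeLaMare-type) collapse of the endoperoxide by removal of the less hindered C5–H give the 4-substituted 5-hydroxybutenolide; at −78 °C the furan should outpace the ene reaction of the hindered alkenes, and the carbinol centre is untouched.

Step 17
Reactants: 22 hydroxybutenolide
Product: 24 target butenolide, via hydroxy acid 23 (not isolated)
Conditions: NaBH4, EtOH, 0 °C; then aq. HCl to pH 3
Reagents that add atoms: none
Why: NaBH4 reduces the aldehyde of the ring-opened 4-oxo-enoate form of the hydroxybutenolide, and acidification relactonises through the CH2OH that is cis to the carboxyl, giving the 4-substituted furan-2(5H)-one; the secondary carbinol is trans to the carboxyl and cannot lactonise.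

## Compound list

1 | β-cyclocitral (2,6,6-trimethylcyclohex-1-ene-1-carbaldehyde) | CC1=C(C=O)C(C)(C)CCC1 | starting material
2 | β-cyclogeraniol ((2,6,6-trimethylcyclohex-1-en-1-yl)methanol) | CC1=C(CO)C(C)(C)CCC1 | intermediate
3 | β-cyclogeranyl bromide (2-(bromomethyl)-1,3,3-trimethylcyclohex-1-ene) | CC1=C(CBr)C(C)(C)CCC1 | intermediate
4 | β-cyclogeranyl phenyl sulfone ({[(2,6,6-trimethylcyclohex-1-en-1-yl)methyl]sulfonyl}benzene) | CC1=C(CS(=O)(=O)c2ccccc2)C(C)(C)CCC1 | intermediate
5 | 2-(phenylsulfonyl)-2-(2,6,6-trimethylcyclohex-1-en-1-yl)acetic acid (racemic) | CC1=C(C(C(=O)O)S(=O)(=O)c2ccccc2)C(C)(C)CCC1 | intermediate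
6 | tert-butyl 2-(diethoxyphosphoryl)acetate | CCOP(=O)(CC(=O)OC(C)(C)C)OCC | starting material
7 | 5-bromo-2-methylpent-2-ene | CC(C)=CCCBr | starting material
8 | tert-butyl 2-(diethoxyphosphoryl)-6-methylhept-5-enoate (racemic) | CCOP(=O)(OCC)C(CCC=C(C)C)C(=O)OC(C)(C)C | intermediate
9 | tert-butyl 6-methyl-2-methylidenehept-5-enoate | C=C(CCC=C(C)C)C(=O)OC(C)(C)C | intermediate
10 | tert-butyl (5E)-7-hydroxy-6-methyl-2-methylidenehept-5-enoate | C=C(CC/C=C(\C)CO)C(=O)OC(C)(C)C | intermediate
11 | tert-butyl (5E)-7-[(methoxycarbonyl)oxy]-6-methyl-2-methylidenehept-5-enoate | C=C(CC/C=C(\C)COC(=O)OC)C(=O)OC(C)(C)C | intermediate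
12 | (5E)-7-[(methoxycarbonyl)oxy]-6-methyl-2-methylidenehept-5-enoic acid | C=C(CC/C=C(\C)COC(=O)OC)C(=O)O | intermediate
13 | furan-3-carbaldehyde | O=Cc1ccoc1 | starting material
14 | (1R)-1-(furan-3-yl)but-3-en-1-ol | C=CC[C@@H](O)c1ccoc1 | intermediate
15 | (1R)-1-(furan-3-yl)but-3-en-1-yl (5E)-7-[(methoxycarbonyl)oxy]-6-methyl-2-methylidenehept-5-enoate | C=CC[C@@H](OC(=O)C(=C)CC/C=C(\C)COC(=O)OC)c1ccoc1 | intermediate
16 | (2E)-5-[(6R)-6-(furan-3-yl)-2-oxo-5,6-dihydro-2H-pyran-3-yl]-2-methylpent-2-en-1-yl methyl carbonate | O=C1O[C@@H](c2ccoc2)CC=C1CC/C=C(\C)COC(=O)OC | intermediate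
17 | (2E)-5-[(6R)-6-(furan-3-yl)-2-oxo-5,6-dihydro-2H-pyran-3-yl]-2-methylpent-2-en-1-yl 2-(phenylsulfonyl)-2-(2,6,6-trimethylcyclohex-1-en-1-yl)acetate (epimers at the sulfonyl carbon) | CC1=C(C(C(=O)OC/C(C)=C/CCC2=CC[C@H](c3ccoc3)OC2=O)S(=O)(=O)c4ccccc4)C(C)(C)CCC1 | intermediate
18 | (6R)-6-(furan-3-yl)-3-[(3E)-4-methyl-6-(phenylsulfonyl)-6-(2,6,6-trimethylcyclohex-1-en-1-yl)hex-3-en-1-yl]-5,6-dihydro-2H-pyran-2-one (epimers at the sulfonyl carbon) | CC1=C(C(C/C(C)=C/CCC2=CC[C@H](c3ccoc3)OC2=O)S(=O)(=O)c4ccccc4)C(C)(C)CCC1 | intermediate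
19 | (1R,3Z,7E)-1-(furan-3-yl)-4-(hydroxymethyl)-8-methyl-10-(phenylsulfonyl)-10-(2,6,6-trimethylcyclohex-1-en-1-yl)deca-3,7-dien-1-ol (epimers at C10) | CC1=C(C(C/C(C)=C/CC/C(=C/C[C@@H](O)c2ccoc2)CO)S(=O)(=O)c3ccccc3)C(C)(C)CCC1 | intermediate
20 | (1R,3Z,7E)-1-(furan-3-yl)-4-(hydroxymethyl)-8-methyl-10-(2,6,6-trimethylcyclohex-1-en-1-yl)deca-3,7-dien-1-ol | CC1=C(CC/C(C)=C/CC/C(=C/C[C@@H](O)c2ccoc2)CO)C(C)(C)CCC1 | intermediate
21 | furan endoperoxide of 20 (5-substituted 2,3,7-trioxabicyclo[2.2.1]hept-5-ene, bridgehead mixture) | CC1=C(CC/C(C)=C/CC/C(=C/C[C@@H](O)C2=CC3OOC2O3)CO)C(C)(C)CCC1 | intermediate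
22 | 5-hydroxy-4-[(1R,3Z,7E)-1-hydroxy-4-(hydroxymethyl)-8-methyl-10-(2,6,6-trimethylcyclohex-1-en-1-yl)deca-3,7-dien-1-yl]furan-2(5H)-one (hemiacetal epimers) | CC1=C(CC/C(C)=C/CC/C(=C/C[C@@H](O)C2=CC(=O)OC2O)CO)C(C)(C)CCC1 | intermediate
23 | (2E,4R,6Z,10E)-4-hydroxy-3,7-bis(hydroxymethyl)-11-methyl-13-(2,6,6-trimethylcyclohex-1-en-1-yl)trideca-2,6,10-trienoic acid | CC1=C(CC/C(C)=C/CC/C(=C/C[C@@H](O)/C(CO)=C/C(=O)O)CO)C(C)(C)CCC1 | intermediate
24 | 4-[(1R,3Z,7E)-1-hydroxy-4-(hydroxymethyl)-8-methyl-10-(2,6,6-trimethylcyclohex-1-en-1-yl)deca-3,7-dien-1-yl]furan-2(5H)-one | CC1=C(CC/C(C)=C/CC/C(=C/C[C@@H](O)C2=CC(=O)OC2)CO)C(C)(C)CCC1 | target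

## Step count and risks

Total steps: 17. Longest linear sequence: 12 (steps 5–9 and 11–17, from 6 and 7).

**Step 13 (key step).** What may go wrong: protonation of the decarboxylated sulfonyl anion by acid that has not yet been esterified (protodecarboxylation back to 4), base-induced elimination of the π-allyl to a 1,3-diene, or attack at the secondary allyl terminus. The fallback is the classical alkylation of a lithio sulfone with an allylic chloride on a base-stable, silyl-protected chain half; it sets out from 10 (and uses 14 and 4) and comes back at 19.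
- Corey–Kim chlorination of 10 (NCS, Me2S, CH2Cl2, −20 → 0 °C) should give tert-butyl (5E)-7-chloro-6-methyl-2-methylidenehept-5-enoate F1.
- TFA/CH2Cl2 frees (5E)-7-chloro-6-methyl-2-methylidenehept-5-enoic acid F2.
- Steglich esterification with 14 gives (1R)-1-(furan-3-yl)but-3-en-1-yl (5E)-7-chloro-6-methyl-2-methylidenehept-5-enoate F3.
- Ring-closing metathesis (Grubbs II) gives (6R)-3-[(3E)-5-chloro-4-methylpent-3-en-1-yl]-6-(furan-3-yl)-5,6-dihydro-2H-pyran-2-one F4.
- DIBAL-H at −78 °C opens the lactone to (1R,3Z,7E)-9-chloro-1-(furan-3-yl)-4-(hydroxymethyl)-8-methylnona-3,7-dien-1-ol F5.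
- TBSOTf/2,6-lutidine gives the bis(tert-butyldimethylsilyl) ether of the chloro diol F6.
- Sulfone 4, lithiated with n-BuLi in THF/DMPU at −78 °C, is alkylated at its α-carbon by F6 to the bis(tert-butyldimethylsilyl) ether of 19 F7, and TBAF in THF returns 19.

**Step 16.** What may go wrong: ene reaction of singlet oxygen at the tetrasubstituted ring alkene or the trisubstituted alkenes competing with furan cycloaddition, and unselective collapse of the endoperoxide. The fallback avoids singlet oxygen; it sets out from 20 and comes back at 24, bypassing 22. Iridium-catalysed C–H borylation ([Ir(OMe)(cod)]2, 4,4'-di-tert-butyl-2,2'-bipyridine, B2pin2, THF, 50 °C; O–B bonds hydrolysed on work-up) should functionalise the less hindered furan α-position remote from the side chain, giving the 5-(pinacolboryl)furan derivative of 20 F8. Oxidation with NaBO3·4H2O in THF/H2O gives the 2-hydroxyfuran, which tautomerises to the conjugated furan-2(5H)-one 24. Neither reagent attacks isolated alkenes.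

**Step 15.** What may go wrong: protonation of the allyl anion at the ring carbon, which moves the alkene to the exocyclic position, and reductive C–O cleavage at the furyl carbinol under electron-transfer conditions. The fallback moves the C–S cleavage from the electron-transfer/allyl-anion manifold to a π-allyl-palladium hydride substitution, in which hydride goes to the less hindered allyl terminus; it sets out from 19 and comes back at 20. TESCl/imidazole in DMF gives the bis(triethylsilyl) ether of 19 F9, so that alkoxides do not sequester the borohydride. PdCl2(dppp) (cat.) with LiBHEt3 in THF at 0 °C should give the bis(triethylsilyl) ether of 20 F10, and TBAF returns 20.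

Further compounds
F1 | step 13 | tert-butyl (5E)-7-chloro-6-methyl-2-methylidenehept-5-enoate | C=C(CC/C=C(\C)CCl)C(=O)OC(C)(C)C
F2 | step 13 | (5E)-7-chloro-6-methyl-2-methylidenehept-5-enoic acid | C=C(CC/C=C(\C)CCl)C(=O)O
F3 | step 13 | (1R)-1-(furan-3-yl)but-3-en-1-yl (5E)-7-chloro-6-methyl-2-methylidenehept-5-enoate | C=CC[C@@H](OC(=O)C(=C)CC/C=C(\C)CCl)c1ccoc1
F4 | step 13 | (6R)-3-[(3E)-5-chloro-4-methylpent-3-en-1-yl]-6-(furan-3-yl)-5,6-dihydro-2H-pyran-2-one | O=C1O[C@@H](c2ccoc2)CC=C1CC/C=C(\C)CCl
F5 | step 13 | (1R,3Z,7E)-9-chloro-1-(furan-3-yl)-4-(hydroxymethyl)-8-methylnona-3,7-dien-1-ol | OC/C(=C\C[C@@H](O)c1ccoc1)CC/C=C(\C)CCl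
F6 | step 13 | bis(tert-butyldimethylsilyl) ether of F5 | CC(C)(C)[Si](C)(C)OC/C(=C\C[C@@H](O[Si](C)(C)C(C)(C)C)c1ccoc1)CC/C=C(\C)CCl
F7 | step 13 | bis(tert-butyldimethylsilyl) ether of 19 | CC1=C(C(C/C(C)=C/CC/C(=C/C[C@@H](O[Si](C)(C)C(C)(C)C)c2ccoc2)CO[Si](C)(C)C(C)(C)C)S(=O)(=O)c3ccccc3)C(C)(C)CCC1
F8 | step 16 | 5-(4,4,5,5-tetramethyl-1,3,2-dioxaborolan-2-yl)furan derivative of 20 | CC1=C(CC/C(C)=C/CC/C(=C/C[C@@H](O)c2coc(B3OC(C)(C)C(C)(C)O3)c2)CO)C(C)(C)CCC1
F9 | step 15 | bis(triethylsilyl) ether of 19 | CC1=C(C(C/C(C)=C/CC/C(=C/C[C@@H](O[Si](CC)(CC)CC)c2ccoc2)CO[Si](CC)(CC)CC)S(=O)(=O)c3ccccc3)C(C)(C)CCC1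
F10 | step 15 | bis(triethylsilyl) ether of 20 | CC1=C(CC/C(C)=C/CC/C(=C/C[C@@H](O[Si](CC)(CC)CC)c2ccoc2)CO[Si](CC)(CC)CC)C(C)(C)CCC1
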